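(The runs were generated by integration with constants of no real substance; scatter was added.)

The late times asked, 4.0 h in elm and 12 h in maple, lie far beyond the last blue reading at 25.0 min, so I first asked which given numbers had to be known well.

| setting | blue | elm | maple |
|---|---|---|---|
| Z | 0.67 M | 0.67 M | 0.67 M |
| G | 1.01 M | 1.01 M | 1.01 M |
| X | 0.17 M | 0.335 M | 0.335 M |
| E | 0.0335 M | 0.0335 M | 0.0335 M |
| D | 6.7 mM | 6.7 mM | 6.7 mM |
| remark | run made earlier |  |  |
| time |  | 4.0 h | 12 h |

blue run (percent of the Z charged)

| time / min | Q / % | Z / % |
|---|---|---|
| 5.00 | 0.9 | 99.3 |
| 10.0 | 2.5 | 96.5 |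
| 15.0 | 4.3 | 96.3 |
| 20.0 | 5.2 | 94.1 |
| 25.0 | 6.2 | 94.0 |

(readings scatter by 0.5 percentage points)

- the analysis behind the earlier runs scatters by 0.5 percentage points, standard deviation

1. which of these there is most of at the end, counted by the Z in it, elm (Z / Q)
2. which of these there is most of at the end, counted by the Z in it, maple (Z / Q)
3. amount of the one of these that there is most of at the end, in percent of the Z charged, elm
4. amount of the one of these that there is most of at the end, in percent of the Z charged, maple

D is the same in all three flasks, so its value can sit inside a constant. E could be set aside: blue made 0.0415 M of Q, more than the 0.0335 M of E charged, so E is no partner of Z. The charges of Z and G had to be exact. Z is the limiting reagent, and if each Z takes one G, then G falls with Z and the excess of 0.340 M stays. X was the dangerous number. Q gained 2.5% in the first 10.0 min and 1.9 percentage points in the last 10.0 min, a slowing that a scatter of 0.5 points cannot separate from X being consumed. I staked my reckoning on X standing aside, with maple as the test.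

The balance integrates: the logarithm of the fraction of G left over the fraction of Z left equals excess times constant times time. From the last Q reading the constant came to 0.00259 M⁻¹ min⁻¹, the pair constant: the second-order rate constant of Z with G, D inside it. This left Z at 58.9% in elm and 27.6% in maple, so Q leads in maple. The reading at 20.0 min gave 0.00269 M⁻¹ min⁻¹, which moved elm by 1 point.

The forecast gave Z at 57% in elm and Z at 51% in maple, holding that “Q should cap near 50%”.

Elm gave Z at 58.3%, and maple gave Q at 72.3%.

    Z + G + D → D + Q (k = 0.400 M⁻² min⁻¹)
    X + G + D → D + L (k = 0.0460 M⁻² min⁻¹)
    X + E → J (k = 0.0720 M⁻¹ min⁻¹)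

My Z of 58.9% in elm and 27.6% in maple stood against 58.3% and 27.7%. Scaled to the 0.0040 M of D in a neighbour of elm, the pair constant gave Q of 28.5%, and that flask stood at 29.1%. The main reason maple held more Q than elm was the difference in time. With that difference taken away, maple stood at 41.7% of Q instead of 72.3%, a gap of 31 points.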